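The route cuts the benzylic C1''–C2'' bond of the side chain on C8 of ring A. C2'' is allylic to the isopropenyl group, so the whole C9 unit can arrive by γ-selective allyl transfer. A chiral-phosphoric-acid-catalysed allylboration of tri-Boc 8-formylapigenin with an (E)-2,6-dimethylhepta-2,6-dienyl pinacol boronate forms the bond, sets C2'' and unveils the isopropenyl group in one operation. The precursor pair is an aldehyde and a linear allyl boronate, one oxidation level above the target at C1''. The extra oxygen is traceless because C1'' stands ortho to O7. Carbonate transfer gives the quinone methide C1''=C8–C7=O, which borohydride reduces.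

Key step: step 6

Remark: side-chain atoms are numbered C1'' (benzylic) to C6''. C2'' of the target is (R). The same spatial arrangement reads (S) in every compound that carries oxygen on C1'', because C1'' then outranks the isopropenyl carbon. Apigenin and 6-methylhept-5-en-2-one are taken as commercial.

Step 1
Reactants: 1 6-methylhept-5-en-2-one (sulcatone)
Product: 2 (5E)-7-hydroxy-6-methylhept-5-en-2-one
Conditions: SeO2 (cat.), t-BuOOH, CH2Cl2, 0 °C to rt
Reagents that add atoms: tert-butyl hydroperoxide, CC(C)(C)OO; selenium dioxide (oxygen relay), O=[Se]=O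
Why: Riley allylic oxidation (ene reaction, then [2,3]-sigmatropic shift of the allylseleninic acid) attacks the trisubstituted alkene at the methyl group trans to the chain, which should give the (E)-allylic alcohol and leave the ketone untouched at room temperature.

Step 2
Reactants: 2 (5E)-7-hydroxy-6-methylhept-5-en-2-one
Product: 3 (2E)-2,6-dimethylhepta-2,6-dien-1-ol
Conditions: Ph3PCH3Br (2.5 equiv), KOt-Bu (2.4 equiv), THF, 0 °C to rt
Reagents that add atoms: methyltriphenylphosphonium bromide, C[P+](c1ccccc1)(c1ccccc1)c1ccccc1.[Br-]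
Why: Wittig methylenation of an unhindered methyl ketone, in which the extra ylide only deprotonates the free alcohol and the (E)-trisubstituted alkene is not affected.

Step 3
Reactants: 3 (2E)-2,6-dimethylhepta-2,6-dien-1-ol
Product: 4 2-[(2E)-2,6-dimethylhepta-2,6-dien-1-yl]-4,4,5,5-tetramethyl-1,3,2-dioxaborolane
Conditions: B2pin2, [Pd(MeCN)4](BF4)2 (5 mol %), DMSO/MeOH, rt
Reagents that add atoms: bis(pinacolato)diboron, CC1(C)OB(OC1(C)C)B1OC(C)(C)C(C)(C)O1
Why: Palladium-catalysed borylation of an allylic alcohol through an η3-allylpalladium intermediate places boron on the less hindered CH2 terminus and should keep the chain syn, giving the linear (E)-allyl boronate with the isolated 1,1-disubstituted alkene as a spectator.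

Step 4
Reactants: 5 apigenin
Product: 6 8-formylapigenin (5,7-dihydroxy-2-(4-hydroxyphenyl)-4-oxo-4H-chromene-8-carbaldehyde)
Conditions: hexamethylenetetramine, AcOH, 100 °C; then aq. HCl, 70 °C
Reagents that add atoms: hexamethylenetetramine, C1N2CN3CN1CN(C2)C3; water, O
Why: In the Duff reaction the iminium ion from hexamethylenetetramine attacks the phloroglucinol-type ring A, expected at C8 (ortho to the free 7-OH, para to the chelated 5-OH), and internal redox plus hydrolysis gives the aldehyde.

Step 5
Reactants: 6 8-formylapigenin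
Product: 7 8-formylapigenin 5,7,4'-tris(tert-butyl carbonate)
Conditions: Boc2O (3.6 equiv), i-Pr2NEt, DMAP (cat.), THF, 0 °C to rt
Reagents that add atoms: di-tert-butyl dicarbonate, CC(C)(C)OC(=O)OC(=O)OC(C)(C)C
Why: DMAP-catalysed O-acylation of all three phenols gives a toluene-soluble, more electrophilic aldehyde and places on O7 the carbonate that step 7 needs.

Step 6
Reactants: 7 8-formylapigenin 5,7,4'-tris(tert-butyl carbonate); 4 (E)-2,6-dimethylhepta-2,6-dienyl pinacol boronate
Product: 9 8-[(1S,2S)-1-hydroxy-5-methyl-2-(prop-1-en-2-yl)hex-5-en-1-yl]apigenin 5,7,4'-tris(tert-butyl carbonate), via pinacol borate ester 8 (not isolated)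
Conditions: 4 (1.3 equiv), (S)-TRIP (10 mol %), 4 Å MS, toluene, −30 to 0 °C; pH 7 buffer work-up
Reagents that add atoms: none
Why: The phosphoric acid hydrogen-bonds to a pinacol oxygen of 4 and to the formyl C–H of 7, boron binds the aldehyde oxygen, and the γ-carbon of 4 (the future C2'') attacks the formyl carbon (the future C1'') through a closed six-membered chair while the C=C shifts and becomes the isopropenyl group. The closest known reaction type is the chiral-phosphoric-acid-catalysed crotylboration of aryl aldehydes with pinacol allyl boronates. No ring is closed in the product; the chair exists only in the transition state. C2'' is controlled by the (E)-geometry of 4, which puts the 3-methylbut-3-enyl chain equatorial and fixes the anti C1''/C2'' relation, and C1'' by (S)-TRIP, which by analogy with simple aryl aldehydes should expose the Si face, so the (1S,2S)-carbinol is expected, whose C2'' has the arrangement of the (R)-centre of 13. The step needs γ- over α-regioselectivity (secured by the closed transition state) and chemoselectivity for the aldehyde over the C4 carbonyl of ring C and the carbonates (a pinacol allyl boronate adds only to the aldehyde, which the three carbonates make more electrophilic). Any (Z)-4 ends up in the syn diastereomer, which can be removed by chromatography here, before the C1'' stereocentre is erased.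

Step 7
Reactants: 9 (1S,2S)-carbinol tris(tert-butyl carbonate)
Product: 13 8-[(2R)-5-methyl-2-(prop-1-en-2-yl)hex-5-en-1-yl]apigenin (target), via benzylic tert-butyl carbonate 10 (not isolated), via ortho-quinone methide 11 (not isolated), via bis-Boc phenol 12 (not isolated)
Conditions: NaBH4, THF/H2O, 0 °C to rt; then MeOH, K2CO3 (cat.), rt; aq. NH4Cl
Reagents that add atoms: none
Why: In the basic borohydride medium the carbinol oxygen takes over the neighbouring O7 Boc group through a six-membered transition state, the freed 7-phenoxide expels tert-butyl carbonate to give quinone methide 11, hydride adds 1,4 at C1'' (reductive ortho-quinone methide deoxygenation of an O-acyl salicyl alcohol) without touching C2'', the alkenes or the borohydride-inert flavone carbonyl, and base-catalysed methanolysis then removes the two remaining aryl carbonates.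

Compound list
1 | 6-methylhept-5-en-2-one (sulcatone) | CC(=O)CCC=C(C)C | starting material
2 | (5E)-7-hydroxy-6-methylhept-5-en-2-one | CC(=O)CC/C=C(\C)CO | intermediate
3 | (2E)-2,6-dimethylhepta-2,6-dien-1-ol | C=C(C)CC/C=C(\C)CO | intermediate
4 | 2-[(2E)-2,6-dimethylhepta-2,6-dien-1-yl]-4,4,5,5-tetramethyl-1,3,2-dioxaborolane | C=C(C)CC/C=C(\C)CB1OC(C)(C)C(C)(C)O1 | intermediate
5 | apigenin, 5,7-dihydroxy-2-(4-hydroxyphenyl)-4H-chromen-4-one | O=c1cc(-c2ccc(O)cc2)oc2cc(O)cc(O)c12 | starting material
6 | 8-formylapigenin | O=Cc1c(O)cc(O)c2c(=O)cc(-c3ccc(O)cc3)oc12 | intermediate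
7 | 8-formylapigenin 5,7,4'-tris(tert-butyl carbonate) | O=Cc1c(OC(=O)OC(C)(C)C)cc(OC(=O)OC(C)(C)C)c2c(=O)cc(-c3ccc(OC(=O)OC(C)(C)C)cc3)oc12 | intermediate
8 | pinacol borate ester of the (1S,2S)-carbinol 9 | C=C(C)CC[C@H]([C@H](OB4OC(C)(C)C(C)(C)O4)c1c(OC(=O)OC(C)(C)C)cc(OC(=O)OC(C)(C)C)c2c(=O)cc(-c3ccc(OC(=O)OC(C)(C)C)cc3)oc12)C(=C)C | intermediate
9 | 8-[(1S,2S)-1-hydroxy-5-methyl-2-(prop-1-en-2-yl)hex-5-en-1-yl]apigenin 5,7,4'-tris(tert-butyl carbonate) | C=C(C)CC[C@H]([C@H](O)c1c(OC(=O)OC(C)(C)C)cc(OC(=O)OC(C)(C)C)c2c(=O)cc(-c3ccc(OC(=O)OC(C)(C)C)cc3)oc12)C(=C)C | intermediate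
10 | (1S,2S)-benzylic tert-butyl carbonate with free 7-OH (Boc moved from O7 to the C1'' oxygen), 5,4'-bis(tert-butyl carbonate) | C=C(C)CC[C@H]([C@H](OC(=O)OC(C)(C)C)c1c(O)cc(OC(=O)OC(C)(C)C)c2c(=O)cc(-c3ccc(OC(=O)OC(C)(C)C)cc3)oc12)C(=C)C | intermediate
11 | ortho-quinone methide (C1''=C8, C7=O), (R) at C2'', 5,4'-bis(tert-butyl carbonate) | C=C(C)CC[C@H](C=C1C(=O)C=C(OC(=O)OC(C)(C)C)C2=C1OC(=CC2=O)c1ccc(OC(=O)OC(C)(C)C)cc1)C(=C)C | intermediate
12 | 8-[(2R)-5-methyl-2-(prop-1-en-2-yl)hex-5-en-1-yl]apigenin 5,4'-bis(tert-butyl carbonate), free 7-OH | C=C(C)CC[C@H](Cc1c(O)cc(OC(=O)OC(C)(C)C)c2c(=O)cc(-c3ccc(OC(=O)OC(C)(C)C)cc3)oc12)C(=C)C | intermediate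
13 | 5,7-dihydroxy-2-(4-hydroxyphenyl)-8-[(2R)-5-methyl-2-(prop-1-en-2-yl)hex-5-en-1-yl]-4H-chromen-4-one | C=C(C)CC[C@H](Cc1c(O)cc(O)c2c(=O)cc(-c3ccc(O)cc3)oc12)C(=C)C | target

Total step count: 7
Longest linear sequence: 5 steps (steps 1, 2, 3, 6, 7; the apigenin branch is 4 steps)

Steps most likely to fail

**Step 6.** The formyl group is flanked by O1 and the O7 carbonate. The addition may therefore be slow, and the catalyst may lose its grip on the aldehyde face, giving poor facial selectivity. The fallback drops catalyst control and resolves.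
- It sets out from 7 and 4. The uncatalysed thermal allylboration (toluene, 40 °C) still runs through the closed chair. It should give the anti carbinol as a racemate, that is 9 together with its (1R,2R)-enantiomer F1.
- Steglich esterification with (S)-O-methylmandelic acid turns the pair into two diastereomeric esters. These are the (S)-O-methylmandelate of the (1S,2S)-carbinol F2 and the (S)-O-methylmandelate of the (1R,2R)-carbinol F3. They are separated by chromatography or crystallisation.
- F2 needs no hydrolysis. Under NaBH4, K2CO3, MeOH/THF the O7 carbonate is methanolysed and the 7-phenoxide expels the mandelate. The sequence comes back to the route at quinone methide 11 and runs on to 13.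

**Step 7.** Three processes threaten this step.
- The O7 carbonate may be lost intermolecularly before it is transferred.
- The quinone methide may undergo a [1,5]-hydrogen shift from C2'', which would erase the stereocentre.
- The quinone methide may add intramolecularly to the pendant 1,1-disubstituted alkene.

The fallback replaces the polar pathway with a radical Barton–McCombie deoxygenation.
- It sets out from 9. Phenyl chlorothionoformate and pyridine (CH2Cl2, 0 °C) give the O-phenyl thionocarbonate F4.
- Bu3SnH at high concentration with AIBN (toluene, 80 °C) gives the tri-Boc protected target F5. The stabilised benzylic radical should close only slowly onto the methyl-substituted alkene compared with hydrogen transfer.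
- K2CO3 in MeOH then removes the three carbonates, and the sequence comes back to the route at 13.

**Step 4.** Positional selectivity may be poor, through attack at C6 or on ring B or through double formylation. The fallback separates C–C bond formation from oxidation.
- It sets out from 5. A Mannich aminomethylation with bis(dimethylamino)methane (2-propanol, reflux), which is known to favour C8 in 5,7-dihydroxyflavones, gives 8-[(dimethylamino)methyl]apigenin F6. This base can be purified by acid–base extraction and crystallisation.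
- Sommelet-type oxidation of F6 (hexamethylenetetramine, AcOH, 100 °C; then aq. HCl) comes back to the route at 6.

Further compounds
F1 | step 6 | (1R,2R)-enantiomer of carbinol 9 | C=C(C)CC[C@@H]([C@@H](O)c1c(OC(=O)OC(C)(C)C)cc(OC(=O)OC(C)(C)C)c2c(=O)cc(-c3ccc(OC(=O)OC(C)(C)C)cc3)oc12)C(=C)C
F2 | step 6 | (S)-O-methylmandelate of the (1S,2S)-carbinol 9 | C=C(C)CC[C@H]([C@H](OC(=O)[C@@H](OC)c4ccccc4)c1c(OC(=O)OC(C)(C)C)cc(OC(=O)OC(C)(C)C)c2c(=O)cc(-c3ccc(OC(=O)OC(C)(C)C)cc3)oc12)C(=C)C
F3 | step 6 | (S)-O-methylmandelate of the (1R,2R)-carbinol F1 | C=C(C)CC[C@@H]([C@@H](OC(=O)[C@@H](OC)c4ccccc4)c1c(OC(=O)OC(C)(C)C)cc(OC(=O)OC(C)(C)C)c2c(=O)cc(-c3ccc(OC(=O)OC(C)(C)C)cc3)oc12)C(=C)C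
F4 | step 7 | O-phenyl thionocarbonate of the (1S,2S)-carbinol 9 | C=C(C)CC[C@H]([C@H](OC(=S)Oc4ccccc4)c1c(OC(=O)OC(C)(C)C)cc(OC(=O)OC(C)(C)C)c2c(=O)cc(-c3ccc(OC(=O)OC(C)(C)C)cc3)oc12)C(=C)C
F5 | step 7 | 8-[(2R)-5-methyl-2-(prop-1-en-2-yl)hex-5-en-1-yl]apigenin 5,7,4'-tris(tert-butyl carbonate) | C=C(C)CC[C@H](Cc1c(OC(=O)OC(C)(C)C)cc(OC(=O)OC(C)(C)C)c2c(=O)cc(-c3ccc(OC(=O)OC(C)(C)C)cc3)oc12)C(=C)C
F6 | step 4 | 8-[(dimethylamino)methyl]apigenin | CN(C)Cc1c(O)cc(O)c2c(=O)cc(-c3ccc(O)cc3)oc12
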